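Ring A of this flavone carries oxygen on four adjacent carbons (C5, C6, C7, C8), and the C5 and C8 oxygens are para to each other. This is the footprint of a squaric ester inserted between C4a and C8a of a 4-pyranone.
Retrosynthesis: unmask 5'-OH (Bn) and 7-OH (t-Bu) and remove the 8-O-methyl group. Then cut C4a–C5 and C8–C8a to reach iodopyranone 12 and mixed squarate 15, and cut C2–C1' to reach diiodopyranone 9 and aryl bromide 5.
Forward: ring C is bought as pyromeconic acid and fully halogenated before the easily iodinated ring B is attached. Ring B (from 2,4-dimethoxybenzaldehyde) is joined at C2 by a site-selective Negishi coupling, and ring A is closed last by squarate addition and thermal ring expansion.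
Oxygen differentiation: 6-OMe and 7-Ot-Bu come from the two different ester groups of the squarate, and 5-OH is set apart from 8-OH by its hydrogen bond to C4=O.
Stereochemistry: there is none to set. The only sp3 stereocentre on the way (the carbinol carbon of 17) is racemic and disappears on ring opening.

Key step: step 10

Remark: the target SMILES has no stereodescriptor and the C2–C1' axis is not hindered enough to be configurationally stable. The compound is therefore treated as achiral, and the single-enantiomer requirement needs no extra measure.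

Step 1
Reactants: 1 2,4-dimethoxybenzaldehyde
Product: 3 2,4-dimethoxyphenol, via aryl formate 2 (not isolated)
Conditions: 30% aq H2O2, cat. H2SO4, MeOH, rt
Reagents that add atoms: hydrogen peroxide, OO
Why: In this acid-catalysed Dakin-type (Baeyer–Villiger) oxidation the electron-rich aryl group migrates to oxygen, and methanol cleaves the formate 2 in the same flask.

Step 2
Reactants: 3 2,4-dimethoxyphenol
Product: 4 1-(benzyloxy)-2,4-dimethoxybenzene
Conditions: BnBr, K2CO3, DMF, rt
Reagents that add atoms: benzyl bromide, BrCc1ccccc1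
Why: This is a Williamson ether synthesis on the phenoxide, and the benzyl ether should survive the organometallic, thermal and acidic steps ahead and leave by hydrogenolysis at the end.

Step 3
Reactants: 4 1-(benzyloxy)-2,4-dimethoxybenzene
Product: 5 1-(benzyloxy)-5-bromo-2,4-dimethoxybenzene
Conditions: NBS, MeCN, 0 °C to rt
Reagents that add atoms: N-bromosuccinimide, O=C1CCC(=O)N1Br
Why: Electrophilic aromatic bromination should go to C5, which is para to one methoxy group and ortho to the other, because C3 is hindered between the two methoxy groups and C6 is activated only by the benzyloxy group.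

Step 4
Reactants: 6 pyromeconic acid (3-hydroxy-4H-pyran-4-one)
Product: 7 3-hydroxy-2-iodo-4H-pyran-4-one
Conditions: NIS, MeCN, rt, dark
Reagents that add atoms: N-iodosuccinimide, O=C1CCC(=O)N1I
Why: Electrophilic substitution of the enolic hydroxypyranone occurs at C2, next to the hydroxyl-bearing carbon, which is the site where kojic and pyromeconic acid are halogenated and aminomethylated.

Step 5
Reactants: 7 3-hydroxy-2-iodo-4H-pyran-4-one
Product: 8 2-iodo-3-methoxy-4H-pyran-4-one
Conditions: MeI, K2CO3, acetone, 40 °C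
Reagents that add atoms: iodomethane, CI
Why: Williamson O-methylation of the acidic enol is routine for maltol and kojic acid, and it installs the future flavone 3-OMe.

Step 6
Reactants: 8 2-iodo-3-methoxy-4H-pyran-4-one
Product: 9 2,5-diiodo-3-methoxy-4H-pyran-4-one
Conditions: I2, (NH4)2Ce(NO3)6, MeCN, 70 °C
Reagents that add atoms: iodine, II
Why: This is the oxidative α-iodination of a vinylogous ester used for C3 of chromones and flavones and C5 of uracils; C5 is the only nucleophilic ring carbon left, and the step is run before ring B is present because a trialkoxyarene would be iodinated or oxidised first.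

Step 7
Reactants: 5 1-(benzyloxy)-5-bromo-2,4-dimethoxybenzene; 9 2,5-diiodo-3-methoxy-4H-pyran-4-one
Product: 12 2-[5-(benzyloxy)-2,4-dimethoxyphenyl]-5-iodo-3-methoxy-4H-pyran-4-one, via aryllithium 10 (not isolated), via arylzinc chloride 11 (not isolated)
Conditions: 5, n-BuLi, THF, −78 °C; ZnCl2, −78 °C to rt; then 9 (slight excess), cat. Pd(PPh3)4, THF, 0 °C to rt
Reagents that add atoms: none
Why: Bromine–lithium exchange and transmetalation give 11, and in the site-selective Negishi coupling Pd(0) should insert first into the C2–I bond (α to the ring oxygen and β to the carbonyl, a vinylogous acyl iodide), as in the β-selective couplings of 3,4-dibromofuran-2(5H)-one and 2,3-dibromoindenone, so the C5–I bond is kept.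

Step 8
Reactants: 13 dimethyl squarate
Product: 14 3-hydroxy-4-methoxycyclobut-3-ene-1,2-dione (methyl hydrogen squarate)
Conditions: NaOH (1 equiv), THF–H2O, 0 °C; then aq HCl
Reagents that add atoms: sodium hydroxide, [Na+].[OH-]
Why: Hydroxide displaces one methoxy group by addition–elimination at a vinylogous ester carbon, and the delocalised monoanion formed is no longer electrophilic, so hydrolysis stops after one ester.

Step 9
Reactants: 14 3-hydroxy-4-methoxycyclobut-3-ene-1,2-dione
Product: 15 3-tert-butoxy-4-methoxycyclobut-3-ene-1,2-dione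
Conditions: Cl3CC(=NH)Ot-Bu, CH2Cl2–THF, 0 °C to rt (14 added slowly to the imidate)
Reagents that add atoms: tert-butyl 2,2,2-trichloroacetimidate, CC(C)(C)OC(=N)C(Cl)(Cl)Cl
Why: In this trichloroacetimidate esterification without added acid the strongly acidic 14 protonates the imidate, the squarate anion captures the tert-butyl cation, and its two equivalent oxygens give the same product.

Step 10
Reactants: 12 2-[5-(benzyloxy)-2,4-dimethoxyphenyl]-5-iodo-3-methoxy-4H-pyran-4-one; 15 3-tert-butoxy-4-methoxycyclobut-3-ene-1,2-dione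
Product: 19 2-[5-(benzyloxy)-2,4-dimethoxyphenyl]-7-tert-butoxy-5,8-dihydroxy-3,6-dimethoxy-4H-chromen-4-one, via pyranonylmagnesium chloride 16 (not isolated), via cyclobutenone adduct 17 (not isolated), via dienylketene 18 (not isolated)
Conditions: i-PrMgCl·LiCl, THF, −78 to −40 °C; 15, −78 °C; aq NH4Cl at −78 °C; crude 17 in degassed toluene, 110 °C, Ar
Reagents that add atoms: none
Why: Iodine–magnesium exchange on the α-iodo vinylogous ester 12 gives 16, a β-oxygenated alkenylmagnesium of the kind known from 5-iodo-1,3-dioxin-4-ones and 5-iodouracils and kept cold enough not to eject the ring oxygen, and 16 adds 1,2 to a squarate carbonyl to make C4a–C5. In hot toluene 17 opens by a conrotatory 4π process in which the hydroxyl group turns outward, so that in 18 the pyranonyl group lies cis to the ketene; ring A (six-membered, carbocyclic) then closes by 6π electrocyclisation of the ketene carbon onto the C6–H carbon of the pyranone (C8–C8a), and a proton shift from C8a to oxygen delivers the 5,8-hydroquinone. The closest known reaction type is the Moore ring expansion of 4-alkenyl- and 4-heteroaryl-4-hydroxycyclobutenones made from squarate esters. The carbinol carbon of 17 is the only stereocentre formed; it is racemic and is lost on ring opening, so nothing has to be controlled. The selectivity needed is attack at the carbonyl next to the methoxy-bearing carbon, which puts OMe on C6 and Ot-Bu on C7: the tert-butoxy group screens its own neighbouring carbonyl and, being crowded, conjugates less well with the vinylogous carbonyl that is to be attacked, so steric and electronic bias act in the same direction. Closure has no regiochemical choice, because the second neighbour of the pyranone carbon that carries the cyclobutenone is the C4 carbonyl carbon.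

Step 11
Reactants: 19 2-[5-(benzyloxy)-2,4-dimethoxyphenyl]-7-tert-butoxy-5,8-dihydroxy-3,6-dimethoxy-4H-chromen-4-one
Product: 20 2-[5-(benzyloxy)-2,4-dimethoxyphenyl]-7-tert-butoxy-5-hydroxy-3,6,8-trimethoxy-4H-chromen-4-one
Conditions: MeI (1.1 equiv), K2CO3, degassed acetone, rt, Ar
Reagents that add atoms: iodomethane, CI
Why: This is the partial Williamson methylation practised on 5,8-dihydroxyflavones, in which the chelated 5-OH is neither readily deprotonated nor nucleophilic, so only the 8-phenoxide should be alkylated, with air excluded because the hydroquinone is oxidisable.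

Step 12
Reactants: 20 2-[5-(benzyloxy)-2,4-dimethoxyphenyl]-7-tert-butoxy-5-hydroxy-3,6,8-trimethoxy-4H-chromen-4-one
Product: 21 2-[5-(benzyloxy)-2,4-dimethoxyphenyl]-5,7-dihydroxy-3,6,8-trimethoxy-4H-chromen-4-one
Conditions: TFA–CH2Cl2 1:4, 0 °C to rt
Reagents that add atoms: none
Why: Acidolysis of the aryl tert-butyl ether (E1 loss of the tert-butyl cation as isobutene) is fast under conditions that leave methyl and benzyl aryl ethers intact.

Step 13
Reactants: 21 2-[5-(benzyloxy)-2,4-dimethoxyphenyl]-5,7-dihydroxy-3,6,8-trimethoxy-4H-chromen-4-one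
Product: 22 5,7-dihydroxy-2-(5-hydroxy-2,4-dimethoxyphenyl)-3,6,8-trimethoxy-4H-chromen-4-one (target)
Conditions: H2 (1 atm), 10% Pd/C, EtOAc–MeOH, rt
Reagents that add atoms: none
Why: Catalytic hydrogenolysis of the benzyl aryl ether frees 5'-OH, while the tetrasubstituted C2=C3 bond of the flavone and the methyl ethers are not touched under these mild conditions.

Compound list
1 | 2,4-dimethoxybenzaldehyde | COc1ccc(C=O)c(OC)c1 | starting material
2 | 2,4-dimethoxyphenyl formate | COc1ccc(OC=O)c(OC)c1 | intermediate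
3 | 2,4-dimethoxyphenol | COc1ccc(O)c(OC)c1 | intermediate
4 | 1-(benzyloxy)-2,4-dimethoxybenzene | COc1ccc(OCc2ccccc2)c(OC)c1 | intermediate
5 | 1-(benzyloxy)-5-bromo-2,4-dimethoxybenzene | COc1cc(OC)c(OCc2ccccc2)cc1Br | intermediate
6 | pyromeconic acid (3-hydroxy-4H-pyran-4-one) | O=c1ccocc1O | starting material
7 | 3-hydroxy-2-iodo-4H-pyran-4-one | O=c1ccoc(I)c1O | intermediate
8 | 2-iodo-3-methoxy-4H-pyran-4-one | COc1c(I)occc1=O | intermediate
9 | 2,5-diiodo-3-methoxy-4H-pyran-4-one | COc1c(I)occ(I)c1=O | intermediate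
10 | [5-(benzyloxy)-2,4-dimethoxyphenyl]lithium | [Li]c1cc(OCc2ccccc2)c(OC)cc1OC | intermediate
11 | [5-(benzyloxy)-2,4-dimethoxyphenyl]zinc chloride | Cl[Zn]c1cc(OCc2ccccc2)c(OC)cc1OC | intermediate
12 | 2-[5-(benzyloxy)-2,4-dimethoxyphenyl]-5-iodo-3-methoxy-4H-pyran-4-one | COc1cc(OC)c(-c2occ(I)c(=O)c2OC)cc1OCc1ccccc1 | intermediate
13 | dimethyl squarate (3,4-dimethoxycyclobut-3-ene-1,2-dione) | COC1=C(OC)C(=O)C1=O | starting material
14 | 3-hydroxy-4-methoxycyclobut-3-ene-1,2-dione | COC1=C(O)C(=O)C1=O | intermediate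
15 | 3-tert-butoxy-4-methoxycyclobut-3-ene-1,2-dione | COC1=C(OC(C)(C)C)C(=O)C1=O | intermediate
16 | {6-[5-(benzyloxy)-2,4-dimethoxyphenyl]-5-methoxy-4-oxo-4H-pyran-3-yl}magnesium chloride (LiCl complex) | COc1cc(OC)c(-c2occ([Mg]Cl)c(=O)c2OC)cc1OCc1ccccc1 | intermediate
17 | racemic 4-{6-[5-(benzyloxy)-2,4-dimethoxyphenyl]-5-methoxy-4-oxo-4H-pyran-3-yl}-2-tert-butoxy-4-hydroxy-3-methoxycyclobut-2-en-1-one | COC1=C(OC(C)(C)C)C(=O)C1(O)c1coc(-c2cc(OCc3ccccc3)c(OC)cc2OC)c(OC)c1=O | intermediate
18 | (3Z)-4-{6-[5-(benzyloxy)-2,4-dimethoxyphenyl]-5-methoxy-4-oxo-4H-pyran-3-yl}-2-tert-butoxy-4-hydroxy-3-methoxybuta-1,3-dien-1-one | O=C=C(OC(C)(C)C)/C(OC)=C(/O)c1coc(-c2cc(OCc3ccccc3)c(OC)cc2OC)c(OC)c1=O | intermediate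
19 | 2-[5-(benzyloxy)-2,4-dimethoxyphenyl]-7-tert-butoxy-5,8-dihydroxy-3,6-dimethoxy-4H-chromen-4-one | COc1cc(OC)c(-c2oc3c(O)c(OC(C)(C)C)c(OC)c(O)c3c(=O)c2OC)cc1OCc1ccccc1 | intermediate
20 | 2-[5-(benzyloxy)-2,4-dimethoxyphenyl]-7-tert-butoxy-5-hydroxy-3,6,8-trimethoxy-4H-chromen-4-one | COc1cc(OC)c(-c2oc3c(OC)c(OC(C)(C)C)c(OC)c(O)c3c(=O)c2OC)cc1OCc1ccccc1 | intermediate
21 | 2-[5-(benzyloxy)-2,4-dimethoxyphenyl]-5,7-dihydroxy-3,6,8-trimethoxy-4H-chromen-4-one | COc1cc(OC)c(-c2oc3c(OC)c(O)c(OC)c(O)c3c(=O)c2OC)cc1OCc1ccccc1 | intermediate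
22 | 5,7-dihydroxy-2-(5-hydroxy-2,4-dimethoxyphenyl)-3,6,8-trimethoxy-4H-chromen-4-one (CNP0156395.0, achiral) | COc1cc(OC)c(-c2oc3c(OC)c(O)c(OC)c(O)c3c(=O)c2OC)cc1O | target

Total step count: 13. Longest linear sequence: 8 steps (steps 1–3 or 4–6, then 7 and 10–13).

Steps most likely to fail

Step 10. The magnesium reagent may not discriminate well enough between the two carbonyl groups of the unsymmetrical squarate. Attack at the wrong one would interchange the oxygen substituents of C6 and C7. The fallback removes the regiochemical question and differentiates the two oxygens later by their acidity. It sets out from 12.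
- 12 is exchanged as before to 16 and added to commercial di-tert-butyl squarate to give the symmetric-squarate adduct F1.
- Heating in toluene expands this to the 6,7-di-tert-butoxy hydroquinone F2.
- Methylation of the free 8-OH (MeI, K2CO3) gives the 8-methyl ether F3, and TFA gives the 5,6,7-triol F4.
- One equivalent of BnBr with K2CO3 in DMF alkylates the most acidic 7-OH, as in the baicalein series, to give the 7-benzyl ether F5.
- MeI/K2CO3 then methylates 6-OH while the chelated 5-OH stays free, giving the 6-methyl ether F6.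
- Hydrogenolysis of both benzyl ethers comes back to the route at 22.

Step 7. Site selectivity may erode through oxidative addition at C5–I or a second coupling of the product. The fallback relies on two different halogens instead of two positions of one halogen, and it also bypasses step 6. It sets out from 8.
- Bromination at C5 (NBS, cat. TFA, MeCN) gives 5-bromo-2-iodo-3-methoxy-4H-pyran-4-one F7.
- Negishi coupling with 11 then takes place at the only C–I bond and gives the 5-bromo-2-arylpyranone F8.
- A copper-catalysed aromatic Finkelstein exchange (NaI, CuI, trans-N,N'-dimethylcyclohexane-1,2-diamine, dioxane, 110 °C) comes back to the route at 12.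

Step 11. The electron-rich hydroquinone may be oxidised to the quinone under basic conditions, or methylation may spread to the 5-oxygen. In the fallback the two phenols are differentiated before they exist. It sets out from 17, which is now isolated.
- The tertiary alcohol is silylated (TESOTf, 2,6-lutidine) to give the triethylsilyl ether of the adduct F9.
- The same thermal ring expansion then gives the 5-O-triethylsilyl 8-phenol F10, which is not a free hydroquinone.
- MeI/K2CO3 gives the 8-methyl ether F11.
- TFA in moist CH2Cl2 removes the silyl and tert-butyl groups together and comes back to the route at 21.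

Further compounds
F1 | step 10 | racemic 4-{6-[5-(benzyloxy)-2,4-dimethoxyphenyl]-5-methoxy-4-oxo-4H-pyran-3-yl}-2,3-di-tert-butoxy-4-hydroxycyclobut-2-en-1-one | CC(C)(C)OC1=C(OC(C)(C)C)C(=O)C1(O)c1coc(-c2cc(OCc3ccccc3)c(OC)cc2OC)c(OC)c1=O
F2 | step 10 | 2-[5-(benzyloxy)-2,4-dimethoxyphenyl]-6,7-di-tert-butoxy-5,8-dihydroxy-3-methoxy-4H-chromen-4-one | COc1cc(OC)c(-c2oc3c(O)c(OC(C)(C)C)c(OC(C)(C)C)c(O)c3c(=O)c2OC)cc1OCc1ccccc1
F3 | step 10 | 2-[5-(benzyloxy)-2,4-dimethoxyphenyl]-6,7-di-tert-butoxy-5-hydroxy-3,8-dimethoxy-4H-chromen-4-one | COc1cc(OC)c(-c2oc3c(OC)c(OC(C)(C)C)c(OC(C)(C)C)c(O)c3c(=O)c2OC)cc1OCc1ccccc1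
F4 | step 10 | 2-[5-(benzyloxy)-2,4-dimethoxyphenyl]-5,6,7-trihydroxy-3,8-dimethoxy-4H-chromen-4-one | COc1cc(OC)c(-c2oc3c(OC)c(O)c(O)c(O)c3c(=O)c2OC)cc1OCc1ccccc1
F5 | step 10 | 7-(benzyloxy)-2-[5-(benzyloxy)-2,4-dimethoxyphenyl]-5,6-dihydroxy-3,8-dimethoxy-4H-chromen-4-one | COc1cc(OC)c(-c2oc3c(OC)c(OCc4ccccc4)c(O)c(O)c3c(=O)c2OC)cc1OCc1ccccc1
F6 | step 10 | 7-(benzyloxy)-2-[5-(benzyloxy)-2,4-dimethoxyphenyl]-5-hydroxy-3,6,8-trimethoxy-4H-chromen-4-one | COc1cc(OC)c(-c2oc3c(OC)c(OCc4ccccc4)c(OC)c(O)c3c(=O)c2OC)cc1OCc1ccccc1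
F7 | step 7 | 5-bromo-2-iodo-3-methoxy-4H-pyran-4-one | COc1c(I)occ(Br)c1=O
F8 | step 7 | 2-[5-(benzyloxy)-2,4-dimethoxyphenyl]-5-bromo-3-methoxy-4H-pyran-4-one | COc1cc(OC)c(-c2occ(Br)c(=O)c2OC)cc1OCc1ccccc1
F9 | step 11 | racemic 4-{6-[5-(benzyloxy)-2,4-dimethoxyphenyl]-5-methoxy-4-oxo-4H-pyran-3-yl}-2-tert-butoxy-3-methoxy-4-(triethylsilyloxy)cyclobut-2-en-1-one | COC1=C(OC(C)(C)C)C(=O)C1(O[Si](CC)(CC)CC)c1coc(-c2cc(OCc3ccccc3)c(OC)cc2OC)c(OC)c1=O
F10 | step 11 | 2-[5-(benzyloxy)-2,4-dimethoxyphenyl]-7-tert-butoxy-8-hydroxy-3,6-dimethoxy-5-(triethylsilyloxy)-4H-chromen-4-one | COc1cc(OC)c(-c2oc3c(O)c(OC(C)(C)C)c(OC)c(O[Si](CC)(CC)CC)c3c(=O)c2OC)cc1OCc1ccccc1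
F11 | step 11 | 2-[5-(benzyloxy)-2,4-dimethoxyphenyl]-7-tert-butoxy-3,6,8-trimethoxy-5-(triethylsilyloxy)-4H-chromen-4-one | COc1cc(OC)c(-c2oc3c(OC)c(OC(C)(C)C)c(OC)c(O[Si](CC)(CC)CC)c3c(=O)c2OC)cc1OCc1ccccc1
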